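The pyranone (ring C) is cut at C4–C4a and O1–C2, which separates a fully substituted ring A resorcinol from a ring B aroylacetate. Heating the two without catalyst should C-acylate the arene through an aroylketene and then cyclodehydrate, building ring C in one operation. The step exploits the symmetry of ring A: its only ring C–H (future C4a) sits between two identical hydroxyls (future O1 and 5-OH), so neither the acylation site nor the closing oxygen can be chosen wrongly. The precursors are a 5-benzyloxy-4,6-dimethoxyresorcinol and an ethyl 3,5-bis(benzyloxy)-4-methoxybenzoylacetate; one hydrogenolysis then frees the three remaining phenols.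

Key step: step 7

Assumption: the aryl benzyl ethers, including the one between two methoxy groups on ring A, are taken to survive a short acid-free thermal pulse near 240 °C under argon; benzyl is kept on all three spectator phenols so that a single hydrogenolysis ends the route.

Step 1
Reactants: 1 2,6-dimethoxyphenol
Product: 2 2-(benzyloxy)-1,3-dimethoxybenzene
Conditions: BnBr, K2CO3, DMF, 60 °C
Reagents that add atoms: benzyl bromide, BrCc1ccccc1
Why: Williamson ether synthesis, in which the phenolate formed with K2CO3 displaces bromide from benzyl bromide (SN2) and the two ortho methoxy groups do not prevent O-alkylation of this acidic phenol.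

Step 2
Reactants: 2 2-(benzyloxy)-1,3-dimethoxybenzene
Product: 3 3-(benzyloxy)-1,5-dibromo-2,4-dimethoxybenzene
Conditions: NBS (2.1 equiv), MeCN, 0 °C to rt, dark
Reagents that add atoms: N-bromosuccinimide, O=C1CCC(=O)N1Br
Why: Electrophilic aromatic bromination, directed to C4 and C6 because each is ortho to one methoxy group and para to the other, whereas C5 is activated only by the twisted benzyloxy group, and ionic conditions in the dark spare the benzylic CH2.

Step 3
Reactants: 3 3-(benzyloxy)-1,5-dibromo-2,4-dimethoxybenzene
Product: 4 2,2'-[5-(benzyloxy)-4,6-dimethoxy-1,3-phenylene]bis(4,4,5,5-tetramethyl-1,3,2-dioxaborolane)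
Conditions: B2pin2 (2.6 equiv), Pd(dppf)Cl2 (5 mol %), KOAc, 1,4-dioxane, 90 °C
Reagents that add atoms: bis(pinacolato)diboron, CC1(C)OB(OC1(C)C)B1OC(C)(C)C(C)(C)O1
Why: Miyaura borylation, in which zerovalent palladium inserts into each C–Br bond, the acetate-bound divalent palladium aryl transmetallates with B2pin2 and reductive elimination gives the aryl boronate, a sequence well established for ortho-alkoxy aryl bromides.

Step 4
Reactants: 4 2,2'-[5-(benzyloxy)-4,6-dimethoxy-1,3-phenylene]bis(4,4,5,5-tetramethyl-1,3,2-dioxaborolane)
Product: 5 5-(benzyloxy)-4,6-dimethoxybenzene-1,3-diol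
Conditions: 30% H2O2, aq NaOH, THF, 0 °C, Ar; then Na2S2O3, HCl
Reagents that add atoms: hydrogen peroxide, OO
Why: Oxidation of aryl boronates with alkaline hydrogen peroxide, in which hydroperoxide adds to boron, the aryl group migrates from boron to oxygen and the borate is hydrolysed, so each C–B bond becomes C–OH at the same carbon while benzyl and methyl ethers are inert.

Step 5
Reactants: 6 3,5-dihydroxy-4-methoxybenzoic acid
Product: 8 3,5-bis(benzyloxy)-4-methoxybenzoic acid, via benzyl ester 7 (not isolated)
Conditions: BnBr (3.3 equiv), K2CO3, DMF, 60 °C; DMF removed, then NaOH, MeOH–THF–H2O, 65 °C; HCl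
Reagents that add atoms: benzyl bromide, BrCc1ccccc1; sodium hydroxide, [Na+].[OH-]
Why: Williamson O-benzylation of both phenols and the carboxylate followed by saponification (acyl–oxygen cleavage by hydroxide) of the benzyl ester only, since aryl benzyl ethers are stable to aqueous base.

Step 6
Reactants: 8 3,5-bis(benzyloxy)-4-methoxybenzoic acid, 9 potassium ethyl malonate
Product: 12 ethyl 3-[3,5-bis(benzyloxy)-4-methoxyphenyl]-3-oxopropanoate, via acyl imidazolide 10 (not isolated), via aroylmalonic half ester 11 (not isolated)
Conditions: CDI, THF, rt; then 9, MgCl2, Et3N, MeCN, rt to 40 °C; 1 M HCl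
Reagents that add atoms: none
Why: Masamune–Brooks β-keto ester synthesis, in which the acyl imidazolide acylates the magnesium enolate of the malonate half ester at carbon and the resulting β-keto acid loses CO2 on acidic work-up, under conditions that leave benzyl ethers untouched.

Step 7
Reactants: 5 5-(benzyloxy)-4,6-dimethoxybenzene-1,3-diol, 12 ethyl 3-[3,5-bis(benzyloxy)-4-methoxyphenyl]-3-oxopropanoate
Product: 15 7-(benzyloxy)-2-[3,5-bis(benzyloxy)-4-methoxyphenyl]-5-hydroxy-6,8-dimethoxy-4H-chromen-4-one, via aroylketene 13 (not isolated), via 1,3-diketone 14 (not isolated)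
Conditions: neat melt (or minimal Ph2O), 12 (1.3 equiv), Ar stream, 240 °C (preheated bath or microwave), 10–30 min, EtOH/H2O swept out
Reagents that add atoms: none
Why: Thermal loss of ethanol from 12 gives aroylketene 13, whose ketene carbon is attacked by the only unsubstituted ring carbon of 5 (between the two hydroxyls, para to the benzyloxy group), which forms C4–C4a and, after tautomerisation, 1,3-diketone 14. One of the two equivalent ortho hydroxyls then adds to the aryl ketone carbonyl (6-exo-trig, hemiketal) and water is lost, so that O1–C2 and ring C arise by addition–elimination. The closest known reaction is the Mentzer thermal condensation of phloroglucinol-type phenols with ethyl aroylacetates to 5,7-dioxygenated flavones. No stereocenter is created. The step needs C- over O-acylation and chromone over coumarin formation: O-acylation by the ketene is reversible at this temperature whereas C-acylation followed by dehydration is not, and the absence of acid suppresses Pechmann-type attack of the arene on the ketone carbonyl. Regiochemistry is secured by the substrate, since ring A has a single C–H and both flanking hydroxyls close to the same chromone.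

Step 8
Reactants: 15 7-(benzyloxy)-2-[3,5-bis(benzyloxy)-4-methoxyphenyl]-5-hydroxy-6,8-dimethoxy-4H-chromen-4-one
Product: 16 2-(3,5-dihydroxy-4-methoxyphenyl)-5,7-dihydroxy-6,8-dimethoxy-4H-chromen-4-one
Conditions: H2 (1 atm), 10% Pd/C, THF–MeOH, rt
Reagents that add atoms: none
Why: Catalytic hydrogenolysis of the three benzylic C–O bonds on palladium metal, a standard deprotection of benzyloxyflavones that should leave the chromone C2=C3 bond, the carbonyl and the methyl ethers intact at ambient pressure and temperature.

Compound list
1 | 2,6-dimethoxyphenol | COc1cccc(OC)c1O | starting material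
2 | 2-(benzyloxy)-1,3-dimethoxybenzene | COc1cccc(OC)c1OCc1ccccc1 | intermediate
3 | 3-(benzyloxy)-1,5-dibromo-2,4-dimethoxybenzene | COc1c(Br)cc(Br)c(OC)c1OCc1ccccc1 | intermediate
4 | 2,2'-[5-(benzyloxy)-4,6-dimethoxy-1,3-phenylene]bis(4,4,5,5-tetramethyl-1,3,2-dioxaborolane) | COc1c(B2OC(C)(C)C(C)(C)O2)cc(B2OC(C)(C)C(C)(C)O2)c(OC)c1OCc1ccccc1 | intermediate
5 | 5-(benzyloxy)-4,6-dimethoxybenzene-1,3-diol | COc1c(O)cc(O)c(OC)c1OCc1ccccc1 | intermediate
6 | 3,5-dihydroxy-4-methoxybenzoic acid | COc1c(O)cc(C(=O)O)cc1O | starting material
7 | benzyl 3,5-bis(benzyloxy)-4-methoxybenzoate (not isolated) | COc1c(OCc2ccccc2)cc(C(=O)OCc2ccccc2)cc1OCc1ccccc1 | intermediate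
8 | 3,5-bis(benzyloxy)-4-methoxybenzoic acid | COc1c(OCc2ccccc2)cc(C(=O)O)cc1OCc1ccccc1 | intermediate
9 | potassium ethyl malonate (potassium 3-ethoxy-3-oxopropanoate) | CCOC(=O)CC(=O)[O-].[K+] | starting material
10 | [3,5-bis(benzyloxy)-4-methoxyphenyl](1H-imidazol-1-yl)methanone (not isolated) | COc1c(OCc2ccccc2)cc(C(=O)n2ccnc2)cc1OCc1ccccc1 | intermediate
11 | 2-[3,5-bis(benzyloxy)-4-methoxybenzoyl]-3-ethoxy-3-oxopropanoic acid (racemic, present as its magnesium chelate, not isolated) | CCOC(=O)C(C(=O)O)C(=O)c1cc(OCc2ccccc2)c(OC)c(OCc2ccccc2)c1 | intermediate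
12 | ethyl 3-[3,5-bis(benzyloxy)-4-methoxyphenyl]-3-oxopropanoate | CCOC(=O)CC(=O)c1cc(OCc2ccccc2)c(OC)c(OCc2ccccc2)c1 | intermediate
13 | 3-[3,5-bis(benzyloxy)-4-methoxyphenyl]prop-1-ene-1,3-dione (aroylketene, not isolated) | O=C=CC(=O)c1cc(OCc2ccccc2)c(OC)c(OCc2ccccc2)c1 | intermediate
14 | 1-[4-(benzyloxy)-2,6-dihydroxy-3,5-dimethoxyphenyl]-3-[3,5-bis(benzyloxy)-4-methoxyphenyl]propane-1,3-dione (not isolated) | COc1c(O)c(C(=O)CC(=O)c2cc(OCc3ccccc3)c(OC)c(OCc3ccccc3)c2)c(O)c(OC)c1OCc1ccccc1 | intermediate
15 | 7-(benzyloxy)-2-[3,5-bis(benzyloxy)-4-methoxyphenyl]-5-hydroxy-6,8-dimethoxy-4H-chromen-4-one | COc1c(OCc2ccccc2)cc(-c2cc(=O)c3c(O)c(OC)c(OCc4ccccc4)c(OC)c3o2)cc1OCc1ccccc1 | intermediate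
16 | 2-(3,5-dihydroxy-4-methoxyphenyl)-5,7-dihydroxy-6,8-dimethoxy-4H-chromen-4-one (no stereocenters) | COc1c(O)cc(-c2cc(=O)c3c(O)c(OC)c(O)c(OC)c3o2)cc1O | target

Total step count: 8. Longest linear sequence: 6 (steps 1, 2, 3, 4, 7 and 8); steps 5 and 6 form the second branch.

Steps most likely to fail

Risk 1, step 7. At about 240 °C a benzyl group may be lost or may migrate, above all from the oxygen flanked by two methoxy groups. The electron-rich diol may also oxidise or char before it is acylated, or the reaction may stall at the reversibly O-acylated stage. Fallback (sets out from 5 and 8, returns at 14 and then 15): the same two bonds are made stepwise below 110 °C by an acetophenone and aroyl chloride route of the Baker–Venkataraman type. Diol 5 is C-acetylated at its single ring C–H (Ac2O, BF3·OEt2, 0 °C to rt, Friedel–Crafts/Fries) to give 1-[4-(benzyloxy)-2,6-dihydroxy-3,5-dimethoxyphenyl]ethan-1-one F1. Acid 8 is converted with oxalyl chloride and catalytic DMF in CH2Cl2 into 3,5-bis(benzyloxy)-4-methoxybenzoyl chloride F2. The trilithium salt of F1 (LiN(SiMe3)2, 4.2 equiv, THF, −78 °C) is acylated at carbon by F2 and, after acidic quench, should give 1,3-diketone 14, now isolated. Catalytic TsOH in toluene at 80–100 °C then cyclodehydrates 14 to flavone 15, where the route resumes with step 8.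

Risk 2, step 3. The second borylation may remain incomplete, or protodebromination and protodeboronation on the electron-rich ring may give mono-functionalised material that is hard to separate. Fallback (sets out from 3, returns at 5): the boron detour is replaced by direct C–O coupling. Palladium-catalysed hydroxylation of both C–Br bonds with KOH (Pd2(dba)3, tBuXPhos, 1,4-dioxane–H2O, 100 °C, then HCl) should give diol 5 in one operation, so that steps 3 and 4 are bypassed and no new compound is made (F0).

Risk 3, step 4. The electron-rich resorcinol may be over-oxidised by alkaline peroxide or by air during work-up, purification and storage. Fallback (sets out from 4, returns at 5): the diol is trapped instead of being isolated free. After a buffered oxidation (H2O2, NaHCO3, THF–H2O, 0 °C) the crude extract is acetylated at once (Ac2O, pyridine, cat. DMAP) to 5-(benzyloxy)-4,6-dimethoxy-1,3-phenylene diacetate F3, which should be air-stable and can be purified and stored. K2CO3 in degassed MeOH at 0 °C followed by acidification releases 5 just before step 7.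

Further compounds
F1 | step 7 | 1-[4-(benzyloxy)-2,6-dihydroxy-3,5-dimethoxyphenyl]ethan-1-one | COc1c(O)c(C(C)=O)c(O)c(OC)c1OCc1ccccc1
F2 | step 7 | 3,5-bis(benzyloxy)-4-methoxybenzoyl chloride | COc1c(OCc2ccccc2)cc(C(=O)Cl)cc1OCc1ccccc1
F0 | step 3 | none | none
F3 | step 4 | 5-(benzyloxy)-4,6-dimethoxy-1,3-phenylene diacetate | COc1c(OC(C)=O)cc(OC(C)=O)c(OC)c1OCc1ccccc1
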